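The hydroazulene is cut at C1–C5 and C7–C8. With C6 as a ketone, C5–C6–C7 of the seven-membered ring is an oxyallyl unit and C8–C9–C10–C1 a diene, and the cyclopentane carbons C2–C3–C4 tether the two. One intramolecular oxyallyl cation–diene [4+3] cycloaddition therefore forms both bonds, closes the five- and seven-membered rings and sets the quaternary C1 (with C8 and, after equilibration, C5) under control of the C4 carbinol centre, which comes from (S)-terpinen-4-ol. The precursor 20 is an open-chain chloromethyl ketone carrying the C4 triethylsilyl ether and a stereodefined E,E-dienyl end. The C8 configuration created by that diene later directs the C10 hydroxyl.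

Key step: step 8

Remarks
- Locants: C1 is the methyl-substituted quaternary ring-fusion carbon, C2 and C3 the two CH2 groups of the five-membered ring, C4 the tertiary carbinol carbon carrying isopropyl, C5 the ring-fusion CH, C6 the carbon bearing the 4-methoxybenzoate, C7 the adjoining ring CH2, C8 the methyl-substituted alkene carbon, C9 the alkene CH, C10 the secondary carbinol carbon next to C1. Descriptors of bicyclic compounds refer to these locants.
- Assumption: (S)-terpinen-4-ol of high enantiomeric purity is purchased (ee checked by chiral GC); C4 is never touched, so its purity is that of the target.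
- Check: C4 of 1 keeps its spatial arrangement to the target; the descriptor changes from S to R only through CIP priorities.
- The carbinol centre made in step 5 and the bridgeheads of ozonide 6 form as mixtures and are erased later; their SMILES leave these centres open.
- Carbon bookkeeping: the ring methyl of 1 becomes C10; the C1 methyl is delivered by Me3Al in step 6.

Step 1
Reactants: 1 (S)-terpinen-4-ol; 2 triethylsilyl trifluoromethanesulfonate
Product: 3 triethylsilyl ether of (S)-terpinen-4-ol
Conditions: TESOTf, 2,6-lutidine, CH2Cl2, 0 °C → rt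
Reagents that add atoms: triethylsilyl trifluoromethanesulfonate, CC[Si](CC)(CC)OS(=O)(=O)C(F)(F)F
Why: O-silylation with a silyl triflate and a hindered pyridine base is the standard way to cap a congested tertiary alcohol, and it blocks retro-aldol cleavage and O-alkylation at C4 in the later ketone stages without touching the stereocentre.

Step 2
Reactants: 3 silyl ether; 4 ozone; 5 trimethyl orthoformate
Product: 8 (5S)-7,7-dimethoxy-5-(propan-2-yl)-5-(triethylsilyloxy)heptan-2-one, via ozonide 6 (not isolated), via keto aldehyde 7 (not isolated)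
Conditions: O3, CH2Cl2, −78 °C; PPh3, −78 °C → rt; then HC(OMe)3, MeOH, PPTS (cat.), rt
Reagents that add atoms: ozone, [O-][O+]=O; trimethyl orthoformate, COC(OC)OC
Why: Ozonolysis (Criegee mechanism) cleaves the only alkene and phosphine reduction of ozonide 6 gives keto aldehyde 7, whose aldehyde alone becomes the dimethyl acetal under PPTS because an aldehyde acetalises far faster than a methyl ketone (chemoselective acetalisation), so the two chain ends are differentiated in one flask while the tertiary silyl ether stays intact.

Step 3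
Reactants: 8 keto acetal; 9 diethyl chlorophosphate
Product: 11 (5S)-7,7-dimethoxy-5-(propan-2-yl)-5-(triethylsilyloxy)hept-1-yne, via enol phosphate 10 (not isolated)
Conditions: LiN(iPr)2, THF, −78 °C; ClP(O)(OEt)2, −78 °C → rt; then LiN(iPr)2 (2.3 equiv), −78 °C → rt; H2O
Reagents that add atoms: none
Why: Kinetic deprotonation of the methyl ketone at CH3, O-phosphorylation and amide-induced β-elimination of the enol phosphate is the established conversion of a methyl ketone into a terminal alkyne, and acetal and silyl ether are inert to the amide base.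

Step 4
Reactants: 11 alkyne acetal; 12 water
Product: 13 (3S)-3-(propan-2-yl)-3-(triethylsilyloxy)hept-6-ynal
Conditions: PPTS, acetone/H2O, 50 °C
Reagents that add atoms: water, O
Why: Mild acid-catalysed acetal hydrolysis frees the aldehyde under conditions that the hindered tertiary triethylsilyl ether and the alkyne tolerate.

Step 5
Reactants: 13 alkynal; 14 chloroiodomethane
Product: 15 (2RS,4S)-1-chloro-4-(propan-2-yl)-4-(triethylsilyloxy)oct-7-yn-2-ol
Conditions: ICH2Cl, MeLi·LiBr, THF, −78 °C; NH4Cl (aq), −78 °C
Reagents that add atoms: chloroiodomethane, ClCI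
Why: Chloromethyllithium made by iodine–lithium exchange in the presence of the aldehyde (Barbier mode) adds to the carbonyl group faster than it decomposes or removes the alkyne proton, giving the chlorohydrin by carbenoid 1,2-addition; the new carbinol centre forms without control and is erased in step 7, and the cold quench prevents epoxide closure.

Step 6
Reactants: 15 chlorohydrin alkyne; 16 trimethylaluminium; 17 (E)-1-bromoprop-1-ene
Product: 19 (2RS,4S,7E,9E)-1-chloro-7-methyl-4-(propan-2-yl)-4-(triethylsilyloxy)undeca-7,9-dien-2-ol, via alkenylalane 18 (not isolated)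
Conditions: Me3Al (3.5 equiv), Cp2ZrCl2 (cat.), CH2Cl2, 0 °C → rt; then (E)-BrCH=CHCH3, ZnCl2, Pd(PPh3)4 (cat.), THF, rt
Reagents that add atoms: trimethylaluminium, C[Al](C)C; (E)-1-bromoprop-1-ene, C/C=C/Br
Why: Cp2ZrCl2-catalysed syn-carboalumination of the terminal alkyne (Negishi carboalumination) places methyl on the inner and aluminium on the outer carbon, and Pd(PPh3)4-catalysed coupling of alkenylalane 18 with the E-alkenyl bromide (Negishi coupling) retains both geometries, so the E,E-diene is made stereospecifically and needs no isomer separation; the hydroxyl group travels as its aluminium alkoxide.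

Step 7
Reactants: 19 diene chlorohydrin
Product: 20 (4S,7E,9E)-1-chloro-7-methyl-4-(propan-2-yl)-4-(triethylsilyloxy)undeca-7,9-dien-2-one
Conditions: Dess–Martin periodinane, NaHCO3, CH2Cl2, 0 °C → rt
Reagents that add atoms: none
Why: Dess–Martin oxidation converts the secondary chlorohydrin into the chloromethyl ketone under buffered, non-basic conditions that spare the diene, the silyl ether and the base-sensitive α-chloroketone.

Step 8
Reactants: 20 chloromethyl ketone
Product: 23 trans-fused (1R,4R,5R,8R)-1,8-dimethyl-4-(propan-2-yl)-4-(triethylsilyloxy)hydroazul-9-en-6-one, via oxyallyl cation 21 (not isolated), via cis-fused cycloadduct 22 (not isolated)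
Conditions: Et3N, CF3CH2OH (0.01 M), rt; then DBU (cat.), CH2Cl2, rt
Reagents that add atoms: none
Why: Triethylamine reversibly enolises 20 toward C5, and in the ionising, weakly nucleophilic fluoro alcohol the enol loses chloride from C7 to give the W-shaped oxyallyl cation 21 (C4 syn to oxygen), a two-electron three-carbon unit that adds suprafacially to the s-cis diene, the C1–C5 bond probably leading. The closest known reaction type is the intramolecular [4+3] cycloaddition of α-chloroketone-derived oxyallyl cations with butadienes held by a three-atom tether, which gives hydroazulenones. The five-membered ring closes in a 5-exo sense when the C1=C10 π bond attacks C5 through the C2–C3–C4 tether, and the seven-membered ring closes by the cycloaddition itself when C7 bonds to C8. C1 is set relative to C4 by the fold of the tether (isopropyl on the outer pseudoequatorial site of the nascent cyclopentane, the C4–O bond beside the oxyallyl oxygen, extended approach, so that the C1 methyl faces C4–O); C8 is set relative to C1 by suprafacial addition to the E,E-diene (C8 methyl cis to C2, H8 cis to the C1 methyl); C5 is set thermodynamically, DBU converting any cis-fused adduct 22 into the trans-fused ketone in which C6 avoids isopropyl. The step needs diene π-facial selectivity with respect to C4 and [4+3] periselectivity over Favorskii rearrangement, solvent capture and [3+2] closure; the first rests on the fully substituted C4 centre next to the reacting C5, the second on intramolecularity, high dilution and the non-nucleophilic medium.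

Step 9
Reactants: 23 silyloxy ketone
Product: 24 (1R,4R,5R,8R)-4-hydroxy-1,8-dimethyl-4-(propan-2-yl)hydroazul-9-en-6-one
Conditions: HF·pyridine, pyridine/THF, 0 °C → rt
Reagents that add atoms: none
Why: Fluoride-driven desilylation under pyridine-buffered conditions frees the C4 hydroxyl without the base that would trigger retro-aldol opening of the β-hydroxy ketone.

Step 10
Reactants: 24 hydroxy ketone
Product: 25 (1R,4R,5S,6S,8R)-1,8-dimethyl-4-(propan-2-yl)hydroazul-9-ene-4,6-diol
Conditions: Me4NBH(OAc)3, MeCN/AcOH, −30 °C
Reagents that add atoms: none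
Why: Evans–Saksena hydroxyl-directed reduction: the C4 hydroxyl, which in the trans-fused ketone lies cis to the C5–C6 bond, exchanges onto boron and delivers hydride through a six-membered transition state to the face of C6 that looks toward C4–O, so the 6-hydroxyl ends up on the face opposite the 4-hydroxyl (6S), while the isolated alkene is inert.

Step 11
Reactants: 25 diol; 26 4-methoxybenzoyl chloride
Product: 27 6-O-(4-methoxybenzoyl) derivative of 25
Conditions: 4-MeOC6H4COCl, DMAP, Et3N, CH2Cl2, rt
Reagents that add atoms: 4-methoxybenzoyl chloride, COc1ccc(C(=O)Cl)cc1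
Why: DMAP-catalysed acylation with the acid chloride takes place only at the secondary C6 hydroxyl, because the tertiary C4 hydroxyl flanked by isopropyl is too hindered to be acylated.

Step 12
Reactants: 27 anisoate; 28 3-chloroperoxybenzoic acid
Product: 29 (1S,4R,5S,6S,8R,9R,10S)-9,10-epoxide of 27 on the face of H5
Conditions: mCPBA, NaHCO3, CH2Cl2, 0 °C
Reagents that add atoms: 3-chloroperoxybenzoic acid, OOC(=O)c1cccc(Cl)c1
Why: Prilezhaev epoxidation of the only alkene should occur on the face of H5, anti to the pseudoaxial C1 methyl of the chair-like cycloheptene (the C8 methyl is pseudoequatorial), which sets C9 and the C10–O bond in the configuration of the target.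

Step 13
Reactants: 29 epoxide; 30 diphenyl diselenide; 31 hydrogen peroxide
Product: 34 CNP0211568.1, via hydroxy selenide 32 (not isolated), via selenoxide 33 (not isolated)
Conditions: PhSeSePh, NaBH4, EtOH, rt → reflux; then H2O2 (30%), THF, 0 °C → rt
Reagents that add atoms: none
Why: Epoxide-to-allylic-alcohol transposition by selenolate opening and selenoxide syn-elimination: phenylselenolate attacks C9 with inversion (C10 is neopentyl and screened by the C1 methyl), and the selenoxide eliminates toward H8, which is cis to selenium because the E,E-diene placed H8 on the face of the C1 methyl, and away from the carbinol carbon, so C8=C9 forms and the C10–O bond set in step 12 is never broken.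

Compound list
1 | (S)-terpinen-4-ol, (1S)-4-methyl-1-(propan-2-yl)cyclohex-3-en-1-ol | C1C[C@@](O)(C(C)C)CC=C1C | starting material
2 | triethylsilyl trifluoromethanesulfonate | CC[Si](CC)(CC)OS(=O)(=O)C(F)(F)F | starting material
3 | triethyl{[(1S)-4-methyl-1-(propan-2-yl)cyclohex-3-en-1-yl]oxy}silane | C1C[C@@](O[Si](CC)(CC)CC)(C(C)C)CC=C1C | intermediate
4 | ozone | [O-][O+]=O | starting material
5 | trimethyl orthoformate | COC(OC)OC | starting material
6 | ozonide, (4S)-1-methyl-4-(propan-2-yl)-4-(triethylsilyloxy)-7,8,9-trioxabicyclo[4.2.1]nonane, bridgeheads as a mixture | CC12CC[C@@](O[Si](CC)(CC)CC)(C(C)C)CC(O1)OO2 | intermediate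
7 | (3S)-6-oxo-3-(propan-2-yl)-3-(triethylsilyloxy)heptanal | O=CC[C@](O[Si](CC)(CC)CC)(C(C)C)CCC(C)=O | intermediate
8 | (5S)-7,7-dimethoxy-5-(propan-2-yl)-5-(triethylsilyloxy)heptan-2-one | COC(OC)C[C@](O[Si](CC)(CC)CC)(C(C)C)CCC(C)=O | intermediate
9 | diethyl chlorophosphate | CCOP(=O)(Cl)OCC | starting material
10 | diethyl (5S)-7,7-dimethoxy-5-(propan-2-yl)-5-(triethylsilyloxy)hept-1-en-2-yl phosphate | COC(OC)C[C@](O[Si](CC)(CC)CC)(C(C)C)CCC(=C)OP(=O)(OCC)OCC | intermediate
11 | (5S)-7,7-dimethoxy-5-(propan-2-yl)-5-(triethylsilyloxy)hept-1-yne | COC(OC)C[C@](O[Si](CC)(CC)CC)(C(C)C)CCC#C | intermediate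
12 | water | O | starting material
13 | (3S)-3-(propan-2-yl)-3-(triethylsilyloxy)hept-6-ynal | O=CC[C@](O[Si](CC)(CC)CC)(C(C)C)CCC#C | intermediate
14 | chloroiodomethane | ClCI | starting material
15 | (2RS,4S)-1-chloro-4-(propan-2-yl)-4-(triethylsilyloxy)oct-7-yn-2-ol | ClCC(O)C[C@](O[Si](CC)(CC)CC)(C(C)C)CCC#C | intermediate
16 | trimethylaluminium | C[Al](C)C | starting material
17 | (E)-1-bromoprop-1-ene | C/C=C/Br | starting material
18 | (E)-alkenyl(dimethyl)alane of 15 with the hydroxyl as its dimethylaluminium alkoxide | ClCC(O[Al](C)C)C[C@](O[Si](CC)(CC)CC)(C(C)C)CC/C(C)=C/[Al](C)C | intermediate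
19 | (2RS,4S,7E,9E)-1-chloro-7-methyl-4-(propan-2-yl)-4-(triethylsilyloxy)undeca-7,9-dien-2-ol | ClCC(O)C[C@](O[Si](CC)(CC)CC)(C(C)C)CC/C(C)=C/C=C/C | intermediate
20 | (4S,7E,9E)-1-chloro-7-methyl-4-(propan-2-yl)-4-(triethylsilyloxy)undeca-7,9-dien-2-one | ClCC(=O)C[C@](O[Si](CC)(CC)CC)(C(C)C)CC/C(C)=C/C=C/C | intermediate
21 | oxyallyl cation of 20 (C5–C6–C7, C4 syn to O) | [O-]/C([CH2+])=C\[C@](O[Si](CC)(CC)CC)(C(C)C)CC/C(C)=C/C=C/C | intermediate
22 | cis-fused cycloadduct, C5 epimer of 23 (1R,4R,5S,8R) | O=C1C[C@@H](C)C=C[C@@]2(C)CC[C@@](O[Si](CC)(CC)CC)(C(C)C)[C@@H]12 | intermediate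
23 | trans-fused (1R,4R,5R,8R)-1,8-dimethyl-4-(propan-2-yl)-4-(triethylsilyloxy)hydroazul-9-en-6-one; C1 methyl cis to C4–OSi, H5 and C8 methyl on the opposite face | O=C1C[C@@H](C)C=C[C@@]2(C)CC[C@@](O[Si](CC)(CC)CC)(C(C)C)[C@H]12 | intermediate
24 | (1R,4R,5R,8R)-4-hydroxy-1,8-dimethyl-4-(propan-2-yl)hydroazul-9-en-6-one | O=C1C[C@@H](C)C=C[C@@]2(C)CC[C@@](O)(C(C)C)[C@H]12 | intermediate
25 | (1R,4R,5S,6S,8R)-1,8-dimethyl-4-(propan-2-yl)hydroazul-9-ene-4,6-diol; 6-OH cis to H5 | O[C@H]1C[C@@H](C)C=C[C@@]2(C)CC[C@@](O)(C(C)C)[C@H]12 | intermediate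
26 | 4-methoxybenzoyl chloride | COc1ccc(C(=O)Cl)cc1 | starting material
27 | (1R,4R,5S,6S,8R)-4-hydroxy-1,8-dimethyl-4-(propan-2-yl)hydroazul-9-en-6-yl 4-methoxybenzoate | COc1ccc(C(=O)O[C@H]2C[C@@H](C)C=C[C@@]3(C)CC[C@@](O)(C(C)C)[C@H]23)cc1 | intermediate
28 | 3-chloroperoxybenzoic acid | OOC(=O)c1cccc(Cl)c1 | starting material
29 | (1S,4R,5S,6S,8R,9R,10S)-9,10-epoxide of 27, oxygen on the face of H5 | COc1ccc(C(=O)O[C@H]2C[C@@H](C)[C@H]4O[C@H]4[C@@]3(C)CC[C@@](O)(C(C)C)[C@H]23)cc1 | intermediate
30 | diphenyl diselenide | c1ccccc1[Se][Se]c1ccccc1 | starting material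
31 | hydrogen peroxide | OO | starting material
32 | (1S,4R,5S,6S,8R,9S,10S)-4,10-dihydroxy-9-(phenylselanyl) 6-(4-methoxybenzoate); selenium cis to the C1 methyl and H8 | COc1ccc(C(=O)O[C@H]2C[C@@H](C)[C@H]([Se]c4ccccc4)[C@@H](O)[C@@]3(C)CC[C@@](O)(C(C)C)[C@H]23)cc1 | intermediate
33 | selenoxide of 32 (mixture at selenium) | COc1ccc(C(=O)O[C@H]2C[C@@H](C)[C@H]([Se](=O)c4ccccc4)[C@@H](O)[C@@]3(C)CC[C@@](O)(C(C)C)[C@H]23)cc1 | intermediate
34 | CNP0211568.1, (1S,4R,5S,6S,10R)-4,10-dihydroxy-1,8-dimethyl-4-(propan-2-yl)hydroazul-8-en-6-yl 4-methoxybenzoate | COc1ccc(C(=O)O[C@H]2CC(C)=C[C@@H](O)[C@@]3(C)CC[C@@](O)(C(C)C)[C@H]23)cc1 | target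

Total step count: 13. Longest linear sequence: 13 steps, all from 1.

Steps most likely to fail

Step 8. The oxyallyl cation 21 carries a single alkyl group and may be intercepted before the congested C1–C5 bond forms (solvent capture, Favorskii rearrangement, attack of the silyl ether oxygen on C7). Discrimination between the two diene faces by C4 may also be incomplete; the other fold would give a diastereomer inverted at C1 and C8, which has to be removed by chromatography at 23. Fallback from 20: deprotonation at C7 with LiN(SiMe3)2 (THF, −78 °C) and chlorination with N-chlorosuccinimide should give the dichloromethyl ketone F1. Et3N in CF3CH2OH should ionise F1 to a chlorine-stabilised oxyallyl cation, a longer-lived electrophile of the kind used when the parent cation is too fleeting, which should close to the 7-chloro cycloadduct F2. Zn dust with NH4Cl in MeOH removes the chlorine and DBU equilibrates C5, returning to 23.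

Step 12. The peracid may attack both faces of C9=C10, and only the epoxide anti to the C1 methyl can later eliminate toward H8. Fallback from 27: sensitised photooxygenation (O2, tetraphenylporphyrin, visible light, CH2Cl2) is an ene reaction that can only abstract H8 and therefore puts oxygen on C10 on the face of H8, giving the hydroperoxide F3. PPh3 reduces F3 to the 10-epi allylic alcohol F4. Mitsunobu inversion with chloroacetic acid (PPh3, DIAD, toluene) should give the inverted chloroacetate F5, and brief K2CO3/MeOH at 0 °C removes the chloroacetyl group without touching the anisoate, arriving at 34.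

Step 6. The aluminium alkoxide of the chlorohydrin may retard carboalumination, or the alkenylalane may be protonated before it couples, leaving a 1,1-disubstituted alkene. Fallback from 11: CuCl-catalysed syn-methylboration (B2pin2, MeI, CuCl/Xantphos, NaOtBu, THF) should give the (E)-alkenyl boronate F6. Suzuki coupling of F6 with 17 (PdCl2(dppf), K3PO4, THF/H2O) should give the diene acetal F7. PPTS in wet acetone then frees the diene aldehyde F8, and chloromethyllithium as in step 5 converts F8 into 19.

Further compounds
F1 | step 8 | (4S,7E,9E)-1,1-dichloro-7-methyl-4-(propan-2-yl)-4-(triethylsilyloxy)undeca-7,9-dien-2-one | ClC(Cl)C(=O)C[C@](O[Si](CC)(CC)CC)(C(C)C)CC/C(C)=C/C=C/C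
F2 | step 8 | 7-chloro derivative of 23 (C7 epimers) | O=C1C(Cl)[C@@H](C)C=C[C@@]2(C)CC[C@@](O[Si](CC)(CC)CC)(C(C)C)[C@H]12
F3 | step 12 | 10-epi-10-hydroperoxide of the 8-ene (OOH cis to the C1 methyl) | COc1ccc(C(=O)O[C@H]2CC(C)=C[C@H](OO)[C@@]3(C)CC[C@@](O)(C(C)C)[C@H]23)cc1
F4 | step 12 | 10-epimer of 34 | COc1ccc(C(=O)O[C@H]2CC(C)=C[C@H](O)[C@@]3(C)CC[C@@](O)(C(C)C)[C@H]23)cc1
F5 | step 12 | 10-O-chloroacetate of 34 | COc1ccc(C(=O)O[C@H]2CC(C)=C[C@@H](OC(=O)CCl)[C@@]3(C)CC[C@@](O)(C(C)C)[C@H]23)cc1
F6 | step 6 | 2-[(1E,5S)-7,7-dimethoxy-2-methyl-5-(propan-2-yl)-5-(triethylsilyloxy)hept-1-en-1-yl]-4,4,5,5-tetramethyl-1,3,2-dioxaborolane | COC(OC)C[C@](O[Si](CC)(CC)CC)(C(C)C)CC/C(C)=C/B1OC(C)(C)C(C)(C)O1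
F7 | step 6 | (3S,6E,8E)-1,1-dimethoxy-6-methyl-3-(propan-2-yl)-3-(triethylsilyloxy)deca-6,8-diene | COC(OC)C[C@](O[Si](CC)(CC)CC)(C(C)C)CC/C(C)=C/C=C/C
F8 | step 6 | (3S,6E,8E)-6-methyl-3-(propan-2-yl)-3-(triethylsilyloxy)deca-6,8-dienal | O=CC[C@](O[Si](CC)(CC)CC)(C(C)C)CC/C(C)=C/C=C/C
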